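**Plan**

- Retrosynthesis: the 11-hydroxy quinone methide is unmasked last from an 11,12-dimethoxyarene. Ring D is cut at C10'–O (conjugate borylation of a C7=C10' enone), at C4'–C10' (intramolecular Heck) and at C14–C4' (Suzuki), which leads back to (+)-sabinene and a 14-bromo cis-6-oxoabietatriene. The C6 carbonyl is taken back to the tetralin, the C4 gem-dimethyl group to a C4 ketone, and ring A is contracted by excision of C3 to a cis-fused cyclopentanone (A-nor ketone). That ketone is cut at C7–C8 (Friedel–Crafts), C5–C6 (enolate alkylation) and C9–C10 (conjugate addition).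
- Forward order: ring C is bought; C9–C10 and C5–C6 are made in one pot; ring B is closed; the five-membered ring is expanded to ring A; C4 is dimethylated; C6 is oxidised; the thujene is attached at C14; ring D is closed; C10' is hydroxylated; ring C is oxidised to the quinone methide.
- Feature used by the key step: in the A-nor ketone the carbonyl carbon (future C4) lies between methine C5 (ring-fusion carbon, next to quaternary C10) and methylene C2. This difference lets a diazo carbon (future C3) be inserted only into the C4–C2 bond. The five-membered ring, which can be fused to ring B only in the cis sense, hands the cis H-5/CH3-10 relationship on to ring A.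
- Stereochemistry: C10 by catalyst (asymmetric conjugate addition); C5 by relay from C10 (cis-hydrindanone, carried through the ring expansion); C1' and C5' bought with (+)-sabinene; C4' by substrate control (carbopalladation anti to the cyclopropane CH2); C10' by ligand control.

Key step: step 5

Remark: abietane numbering (C1–C20) is used for the diterpene part and primed thujane numbering (C1'–C6', C10') for the monoterpene part. The target has H-5 and CH3-10 cis (5R,10S) and the ring C carbon C14 syn to the cyclopropane methylene C6' at the spiro carbon C4'. Compounds 1, 3 and 17 are taken as commercial.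

**Step 1**
Reactants: 1 3-isopropylcatechol
Product: 2 1-isopropyl-2,3-dimethoxybenzene
Conditions: MeI, K2CO3, acetone, 56 °C
Reagents that add atoms: iodomethane, CI
Why: Williamson O-methylation of both phenols; no stereocentre is involved.

**Step 2**
Reactants: 2 1-isopropyl-2,3-dimethoxybenzene; 3 3-methylcyclopent-2-en-1-one
Product: 7 tert-butyl 2-[2-(4-isopropyl-2,3-dimethoxyphenyl)-2-methyl-5-oxocyclopentyl]acetate (quaternary carbon S; mainly the epimer with the acetate arm trans to the aryl group), via aryllithium 4 (not isolated), via aryl(dimethyl)alane 5 (not isolated), via aluminium enolate 6 (not isolated)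
Conditions: n-BuLi, TMEDA, Et2O, 0 °C to rt; Me2AlCl, −78 °C to rt; then 3, copper thiophene-2-carboxylate (CuTC, 5 mol %), chiral phosphinamine ligand of the SimplePhos type (enantiomer giving the S centre), Et2O, −30 °C; then MeLi, HMPA, tert-butyl bromoacetate, −30 to 0 °C
Reagents that add atoms: tert-butyl bromoacetate, BrCC(=O)OC(C)(C)C
Why: Directed ortho-metalation places lithium at the only position ortho to a methoxy group (future C9), transmetalation gives the aryl alane, and the copper-catalysed asymmetric conjugate addition to 3 sets the quaternary benzylic centre C10 (S) under catalyst control while generating the aluminium enolate regiospecifically at C5, whose C-alkylation (as the lithium aluminate) should occur mainly anti to the aryl group; the C5 epimers need not be separated because they converge in step 3.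

**Step 3**
Reactants: 7 tert-butyl 2-[2-(4-isopropyl-2,3-dimethoxyphenyl)-2-methyl-5-oxocyclopentyl]acetate
Product: 8 cis-7-isopropyl-8,9-dimethoxy-9b-methyl-1,2,3a,4-tetrahydrocyclopenta[a]naphthalene-3,5(9bH)-dione (A-nor diketone, H-5 and CH3-10 cis)
Conditions: P2O5 in MeSO3H (1:10 w/w), 50 °C
Reagents that add atoms: none
Why: Acidolysis of the tert-butyl ester and intramolecular Friedel–Crafts acylation at C8 (para to the C12 methoxy group and the only free position ortho to the side chain) close ring B; C5 equilibrates through the enol under these conditions and only the epimer with the acyl arm cis to the aryl group can cyclise, so the cis-fused hydrindanone should result by substrate control from C10.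

**Step 4**
Reactants: 8 A-nor diketone
Product: 9 cis-7-isopropyl-8,9-dimethoxy-9b-methyl-1,2,3a,4,5,9b-hexahydro-3H-cyclopenta[a]naphthalen-3-one (A-nor ketone; its carbonyl carbon is the future C4)
Conditions: Et3SiH, CF3CO2H, CH2Cl2, 0 °C to rt
Reagents that add atoms: none
Why: Ionic hydrogenation: the aryl ketone is protonated and reduced through the benzylic cation stabilised by the para methoxy group down to CH2, whereas the non-conjugated cyclopentanone gives no stabilised cation and should survive; no stereocentre changes.

**Step 5**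
Reactants: 9 A-nor ketone
Product: 11 (5S,10S)-11,12-dimethoxy-18,19-dinorabieta-8,11,13-trien-4-one (A/B cis), via alpha-silyl ketone 10 (not isolated)
Conditions: Me3SiCHN2, BF3·OEt2, CH2Cl2, −78 to −30 °C; then 1 M HCl, THF, 0 °C
Reagents that add atoms: (trimethylsilyl)diazomethane, C[Si](C)(C)C=[N+]=[N-]
Why: BF3 activates the C4 carbonyl of 9, the diazo carbon adds from the convex face of the cis-hydrindanone, and the resulting β-oxido diazonium ion loses N2 with a 1,2-shift of the ring bond C4–C2 onto the diazo carbon, which becomes C3, so that the cyclopentanone (C10, C1, C2, C4, C5) is turned into the six-membered ring A (Tiffeneau–Demjanov-type diazoalkane homologation; closest precedent: Lewis-acid-promoted silyldiazomethane ring expansion of 2-substituted cycloalkanones and the D-homo-annulation of 17-oxo steroids). Ring A is not closed by a cyclisation but arises by migration of an existing ring bond, that is, a one-carbon ring expansion in which four of the five bonds of the small ring stay untouched. No stereocentre of the product is made in this step (the silyl-bearing C3 of 10 becomes CH2 on protodesilylation); the cis relationship of H-5 and CH3-10, which the five-membered ring enforced in step 3, is carried over because neither C5 nor C10 takes part. The selectivity that is needed is migration of methylene C2 rather than methine C5: C5 is tertiary, neopentylic (next to quaternary C10) and flanked by ring B, so the preference of the silyl diazoalkane for the less substituted α-carbon directs insertion to the C2 side and leaves the carbonyl at C4, exactly where the gem-dimethyl group is needed. Over-homologation is blocked because the primary product is the hindered α-silyl ketone 10, and the acidic desilylation is kept cold and short so that C5, now α to a six-ring ketone, does not equilibrate.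

**Step 6**
Reactants: 11 (5S,10S)-11,12-dimethoxy-18,19-dinorabieta-8,11,13-trien-4-one
Product: 12 (5R,10S)-11,12-dimethoxyabieta-8,11,13-triene (5-epi series, A/B cis)
Conditions: Me2Zn, TiCl4 (gives Me2TiCl2), CH2Cl2, −40 to 0 °C
Reagents that add atoms: dimethyltitanium dichloride (made in the flask from dimethylzinc, C[Zn]C, and TiCl4), C[Ti](C)(Cl)Cl
Why: Reetz geminal dimethylation: methyl transfer from titanium to the C4 carbonyl, ionisation of the tertiary titanate and capture of the cation by a second Ti–CH3 replace C=O by C(CH3)2 under non-basic conditions, so C5 is not epimerised and no stereocentre is created.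

**Step 7**
Reactants: 12 (5R,10S)-11,12-dimethoxyabieta-8,11,13-triene
Product: 13 (5R,10S)-14-bromo-11,12-dimethoxyabieta-8,11,13-triene
Conditions: NBS, MeCN, 0 °C to rt, dark
Reagents that add atoms: N-bromosuccinimide, O=C1CCC(=O)N1Br
Why: Electrophilic aromatic bromination can only occur at C14, the single unsubstituted position of ring C, which is activated by the para methoxy group at C11.

**Step 8**
Reactants: 13 (5R,10S)-14-bromo-11,12-dimethoxyabieta-8,11,13-triene
Product: 14 (5R,10S)-14-bromo-11,12-dimethoxyabieta-6,8,11,13-tetraene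
Conditions: DDQ, 1,4-dioxane, 90 °C
Reagents that add atoms: none
Why: DDQ abstracts hydride from benzylic C7 (cation stabilised by the para C12 methoxy group) and loss of H-6 gives the styrene-type C6=C7 bond; quaternary C10 prevents aromatisation of ring B and C5 keeps its configuration.

**Step 9**
Reactants: 14 (5R,10S)-14-bromo-11,12-dimethoxyabieta-6,8,11,13-tetraene
Product: 16 (5R,10S)-14-bromo-11,12-dimethoxyabieta-8,11,13-trien-6-one, via epoxide 15 (not isolated)
Conditions: m-CPBA, NaHCO3, CH2Cl2, 0 °C; then ZnI2 (cat.), CH2Cl2, rt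
Reagents that add atoms: 3-chloroperoxybenzoic acid, OOC(=O)c1cccc(Cl)c1
Why: Prilezhaev epoxidation followed by Meinwald rearrangement: the benzylic C7–O bond ionises and a 1,2-hydride shift from C6 gives the 2-tetralone-type C6 ketone regiospecifically; the transient epoxide stereocentres are lost and the mild, catalytic Lewis acid should leave C5 (now α to the ketone) unchanged.

**Step 10**
Reactants: 17 (+)-sabinene [(1R,5R)-4-methylidene-1-isopropylbicyclo[3.1.0]hexane]
Product: 18 sabina ketone [(1S,5R)-5-isopropylbicyclo[3.1.0]hexan-2-one]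
Conditions: O3, CH2Cl2, −78 °C; then Me2S
Reagents that add atoms: ozone, [O-][O+]=O
Why: Ozonolysis with reductive work-up cleaves the exocyclic methylene to the cyclopropyl ketone without touching C1' and C5', which are bought with 17.

**Step 11**
Reactants: 18 sabina ketone
Product: 20 5-isopropylbicyclo[3.1.0]hex-2-en-2-yl trifluoromethanesulfonate (thuj-3-en-4-yl triflate), via lithium enolate 19 (not isolated)
Conditions: LDA, THF, −78 °C; PhNTf2, −78 to 0 °C
Reagents that add atoms: N-phenylbis(trifluoromethanesulfonimide), O=S(=O)(N(c1ccccc1)S(=O)(=O)C(F)(F)F)C(F)(F)F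
Why: Kinetic deprotonation can only occur at C3' because the other α-carbon (C5') is a cyclopropane bridgehead, and O-sulfonylation of the enolate gives the alkenyl triflate.

**Step 12**
Reactants: 20 thuj-3-en-4-yl triflate; 16 (5R,10S)-14-bromo-11,12-dimethoxyabieta-8,11,13-trien-6-one
Product: 22 (5R,10S)-11,12-dimethoxy-14-(thuj-3-en-4-yl)abieta-8,11,13-trien-6-one, via alkenyl boronate 21 (not isolated)
Conditions: B2pin2, PdCl2(PPh3)2, PPh3, KOPh, toluene, 50 °C; then 16, Pd(OAc)2, SPhos, K3PO4, toluene/H2O, 80 °C
Reagents that add atoms: none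
Why: Miyaura borylation of the alkenyl triflate and Suzuki–Miyaura coupling with the hindered aryl bromide (biaryl phosphine ligand for the doubly ortho-substituted partner) join C14 to C4'; a weak phosphate base is used because C5 is α to the C6 ketone, and no stereocentre is formed.

**Step 13**
Reactants: 22 (5R,10S)-11,12-dimethoxy-14-(thuj-3-en-4-yl)abieta-8,11,13-trien-6-one
Product: 24 (E)-enol triflate of the 7-formyl ketone [7-(trifluoromethanesulfonyloxymethylidene) derivative of 22], via sodium enolate 23 (not isolated)
Conditions: NaH, HCO2Et, THF, 0 °C to rt; then PhNTf2, DMF, 0 °C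
Reagents that add atoms: ethyl formate, CCOC=O; N-phenylbis(trifluoromethanesulfonimide), O=S(=O)(N(c1ccccc1)S(=O)(=O)C(F)(F)F)C(F)(F)F
Why: Claisen formylation takes place at C7, the only α-methylene of the ketone, and O-triflation of the dissociated sodium enolate in DMF should give mainly the E enol triflate (OTf trans to the C6 carbonyl, on the side of ring C), the geometry needed for cyclisation.

**Step 14**
Reactants: 24 (E)-enol triflate
Product: 25 spiro dienone (ring D closed: C7=C10' and C2'=C3' double bonds, C4' spiro, 11,12-dimethoxy)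
Conditions: Pd(OAc)2 (10 mol %), PPh3, 1,2,2,6,6-pentamethylpiperidine, MeCN, 80 °C
Reagents that add atoms: none
Why: Intramolecular Mizoroki–Heck reaction (5-exo-trig): the alkenylpalladium at C10' adds to the twisted, non-conjugated C4'=C3' bond with C10' bonding to C4' on the face anti to the cyclopropane methylene C6' (the usual face of attack on bicyclo[3.1.0]hex-2-enes), which should make the spiro quaternary centre C4' with the aryl carbon C14 syn to C6' as in the target, and syn β-hydride elimination can only occur towards C2'.

**Step 15**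
Reactants: 25 spiro dienone
Product: 26 spiro enone (C7=C10' retained, thujane ring saturated)
Conditions: 2-nitrobenzenesulfonylhydrazide, Et3N, CH2Cl2, rt
Reagents that add atoms: none
Why: Diimide reduction is selective for the unpolarised cis-disubstituted C2'=C3' bond over the hindered, conjugated trisubstituted C7=C10' bond and does not open the cyclopropane; no stereocentre is formed.

**Step 16**
Reactants: 26 spiro enone
Product: 28 (10'R)-10'-hydroxy ketone, 11,12-dimethyl ether (C7 epimers), via boryl ketone 27 (not isolated)
Conditions: B2pin2, CuCl (5 mol %), DTBM-SEGPHOS (enantiomer placing boron cis to C5'), NaOtBu (10 mol %), MeOH, THF, rt; then H2O2, pH 7 phosphate buffer, 0 °C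
Reagents that add atoms: hydrogen peroxide, OO
Why: Copper-catalysed conjugate borylation of the enone and stereoretentive oxidation of the C–B bond give the β-hydroxy ketone; the two faces of C10' differ only through the remote thujane atoms C5'–H and C3'H2, so the chiral bisphosphine should control delivery of boron to the face cis to C5', and the C7 configuration formed on protonation is irrelevant because C7 becomes sp2 in step 17.

**Step 17**
Reactants: 28 (10'R)-10'-hydroxy ketone, 11,12-dimethyl ether
Product: 31 target CNP0178265.2, via catechol 29 (not isolated), via ortho-quinone 30 (not isolated)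
Conditions: BCl3, n-Bu4NI, CH2Cl2, −78 to 0 °C; aqueous work-up; then Ag2O, Et2O, rt
Reagents that add atoms: none
Why: Boron trichloride with iodide cleaves both aryl methyl ethers at low temperature, Ag2O oxidises the catechol to the ortho-quinone, and this should tautomerise by shift of H-7 to O-11 to the extended quinone methide (the usual behaviour of 6-oxo-11,12-catechols of the abietane series), which removes the C7 stereocentre and leaves C5, C10, C4', C10', C1' and C5' untouched.

**Compound list**

1 | 3-isopropylcatechol | CC(C)c1cccc(O)c1O | starting material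
2 | 1-isopropyl-2,3-dimethoxybenzene | CC(C)c1cccc(OC)c1OC | intermediate
3 | 3-methylcyclopent-2-en-1-one | CC1=CC(=O)CC1 | starting material
4 | (4-isopropyl-2,3-dimethoxyphenyl)lithium | [Li]c1ccc(C(C)C)c(OC)c1OC | intermediate
5 | (4-isopropyl-2,3-dimethoxyphenyl)dimethylalane | C[Al](C)c1ccc(C(C)C)c(OC)c1OC | intermediate
6 | dimethylaluminium enolate of (S)-3-(4-isopropyl-2,3-dimethoxyphenyl)-3-methylcyclopentanone | C[Al](C)OC1=C[C@](C)(CC1)c1ccc(C(C)C)c(OC)c1OC | intermediate
7 | tert-butyl 2-[(1R,2S)-2-(4-isopropyl-2,3-dimethoxyphenyl)-2-methyl-5-oxocyclopentyl]acetate (arm trans to aryl; formed with its C1 epimer) | CC(C)(C)OC(=O)C[C@H]1C(=O)CC[C@]1(C)c1ccc(C(C)C)c(OC)c1OC | intermediate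
8 | cis-7-isopropyl-8,9-dimethoxy-9b-methyl-1,2,3a,4-tetrahydrocyclopenta[a]naphthalene-3,5(9bH)-dione | CC(C)c1cc2C(=O)C[C@@H]3C(=O)CC[C@]3(C)c2c(OC)c1OC | intermediate
9 | cis-7-isopropyl-8,9-dimethoxy-9b-methyl-1,2,3a,4,5,9b-hexahydro-3H-cyclopenta[a]naphthalen-3-one (A-nor ketone) | CC(C)c1cc2CC[C@@H]3C(=O)CC[C@]3(C)c2c(OC)c1OC | intermediate
10 | 3-(trimethylsilyl) derivative of 11 (C3 epimers) | CC(C)c1cc2CC[C@@H]3C(=O)C([Si](C)(C)C)CC[C@]3(C)c2c(OC)c1OC | intermediate
11 | (5S,10S)-11,12-dimethoxy-18,19-dinorabieta-8,11,13-trien-4-one (A/B cis) | CC(C)c1cc2CC[C@@H]3C(=O)CCC[C@]3(C)c2c(OC)c1OC | intermediate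
12 | (5R,10S)-11,12-dimethoxyabieta-8,11,13-triene (A/B cis) | CC(C)c1cc2CC[C@@H]3C(C)(C)CCC[C@]3(C)c2c(OC)c1OC | intermediate
13 | (5R,10S)-14-bromo-11,12-dimethoxyabieta-8,11,13-triene | CC(C)c1c(Br)c2CC[C@@H]3C(C)(C)CCC[C@]3(C)c2c(OC)c1OC | intermediate
14 | (5R,10S)-14-bromo-11,12-dimethoxyabieta-6,8,11,13-tetraene | CC(C)c1c(Br)c2C=C[C@@H]3C(C)(C)CCC[C@]3(C)c2c(OC)c1OC | intermediate
15 | 6,7-epoxide of 14 (oxygen drawn on the face of H-5) | CC(C)c1c(Br)c2[C@H]4O[C@H]4[C@@H]3C(C)(C)CCC[C@]3(C)c2c(OC)c1OC | intermediate
16 | (5R,10S)-14-bromo-11,12-dimethoxyabieta-8,11,13-trien-6-one | CC(C)c1c(Br)c2CC(=O)[C@@H]3C(C)(C)CCC[C@]3(C)c2c(OC)c1OC | intermediate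
17 | (+)-sabinene, (1R,5R) | C=C1CC[C@]2(C(C)C)C[C@@H]21 | starting material
18 | sabina ketone, (1S,5R)-5-isopropylbicyclo[3.1.0]hexan-2-one | O=C1CC[C@]2(C(C)C)C[C@@H]21 | intermediate
19 | lithium enolate of 18 | [Li]OC1=CC[C@]2(C(C)C)C[C@@H]21 | intermediate
20 | 5-isopropylbicyclo[3.1.0]hex-2-en-2-yl trifluoromethanesulfonate (configuration of 17) | O=S(=O)(OC1=CC[C@]2(C(C)C)C[C@@H]21)C(F)(F)F | intermediate
21 | 2-(5-isopropylbicyclo[3.1.0]hex-2-en-2-yl)-4,4,5,5-tetramethyl-1,3,2-dioxaborolane | CC1(C)OB(OC1(C)C)C1=CC[C@]2(C(C)C)C[C@@H]21 | intermediate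
22 | (5R,10S)-11,12-dimethoxy-14-(thuj-3-en-4-yl)abieta-8,11,13-trien-6-one | CC(C)c1c(C2=CC[C@]3(C(C)C)C[C@@H]32)c2CC(=O)[C@@H]4C(C)(C)CCC[C@]4(C)c2c(OC)c1OC | intermediate
23 | sodium enolate of the 7-hydroxymethylidene derivative of 22 | CC(C)c1c(C2=CC[C@]3(C(C)C)C[C@@H]32)c2C(=C[O-])C(=O)[C@@H]4C(C)(C)CCC[C@]4(C)c2c(OC)c1OC.[Na+] | intermediate
24 | (E)-7-(trifluoromethanesulfonyloxymethylidene) derivative of 22 | CC(C)c1c(C2=CC[C@]3(C(C)C)C[C@@H]32)c2/C(=C\OS(=O)(=O)C(F)(F)F)C(=O)[C@@H]4C(C)(C)CCC[C@]4(C)c2c(OC)c1OC | intermediate
25 | spiro dienone (ring D closed; C7=C10', C2'=C3'; C14 syn to C6' at C4') | CC(C)c1c2c3C(=C[C@]25C=C[C@]6(C(C)C)C[C@@H]65)C(=O)[C@@H]4C(C)(C)CCC[C@]4(C)c3c(OC)c1OC | intermediate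
26 | spiro enone (C7=C10'; saturated thujane) | CC(C)c1c2c3C(=C[C@]25CC[C@]6(C(C)C)C[C@@H]65)C(=O)[C@@H]4C(C)(C)CCC[C@]4(C)c3c(OC)c1OC | intermediate
27 | 10'-(pinacolatoboryl) ketone (boron cis to C5'; C7 epimers) | CC(C)c1c2c3C([C@@H](B8OC(C)(C)C(C)(C)O8)[C@]25CC[C@]6(C(C)C)C[C@@H]65)C(=O)[C@@H]4C(C)(C)CCC[C@]4(C)c3c(OC)c1OC | intermediate
28 | (10'R)-10'-hydroxy ketone, 11,12-dimethyl ether (C7 epimers) | CC(C)c1c2c3C([C@@H](O)[C@]25CC[C@]6(C(C)C)C[C@@H]65)C(=O)[C@@H]4C(C)(C)CCC[C@]4(C)c3c(OC)c1OC | intermediate
29 | 11,12-catechol of 28 (C7 epimers) | CC(C)c1c2c3C([C@@H](O)[C@]25CC[C@]6(C(C)C)C[C@@H]65)C(=O)[C@@H]4C(C)(C)CCC[C@]4(C)c3c(O)c1O | intermediate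
30 | 11,12-ortho-quinone of 29 (C7 epimers) | CC(C)C1=C2C=3C([C@@H](O)[C@]25CC[C@]6(C(C)C)C[C@@H]65)C(=O)[C@@H]4C(C)(C)CCC[C@]4(C)C3C(=O)C1=O | intermediate
31 | CNP0178265.2 (5R,10S,10'S,4'S,1'R,5'S) | CC(C)C1=C2C3=C(C(=O)[C@@H]4C(C)(C)CCC[C@]4(C)C3=C(O)C1=O)[C@@H](O)[C@]21CC[C@]2(C(C)C)C[C@@H]21 | target

**Totals**

Total step count: 17. Longest linear sequence: 15 steps (steps 1 to 9 and 12 to 17); steps 10 and 11 make the thujene fragment.

**Steps most likely to fail, riskiest first**

Step 14. The oxidative addition and insertion may be slow because the enol triflate has the wrong geometry or the thujene face is shielded. Palladium hydride may also re-add to the new vinylcyclopropane and open it, and attack on the wrong face would give the C4' epimer. Fallback by a radical route, setting out from 22 and coming back at 26: 22 is formylated as in step 13 and the sodium enolate 23 is treated in the same flask with Ph3PBr2 to give the (E)-7-(bromomethylidene) ketone F1. Bu3SnH and AIBN in benzene at 80 °C generate the vinyl radical at C10', which should cyclise 5-exo onto C4' anti to the cyclopropane methylene. The resulting C3' radical, which is not adjacent to the cyclopropane, takes hydrogen from the stannane and gives 26 directly, so steps 14 and 15 are replaced.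

Step 16. Conjugate addition to the neopentylic β-carbon C10' may be too slow, or the ligand may not override the substrate bias, so that boron enters trans to C5'. Fallback by epoxidation and reduction, setting out from 26 and coming back at 28: catalyst-controlled nucleophilic epoxidation of the enone (cumene hydroperoxide, La(OiPr)3, BINOL of the appropriate configuration, Ph3AsO, THF) gives the 7,10'-epoxy ketone F2 with oxygen cis to C5'. SmI2 in THF/MeOH at −78 °C cleaves the C7–O bond of the epoxy ketone and gives 28.

Step 6. Ionisation at C4 next to the C5 methine may lead to elimination or to hydride and alkyl shifts instead of the second methyl transfer. Fallback by cyclopropane hydrogenolysis, setting out from 11 and coming back at 12: non-basic methylenation of the ketone (CH2Br2, Zn, TiCl4) gives the 4-methylidene compound F3. Simmons–Smith cyclopropanation (Et2Zn, CH2I2) gives the 4-spirocyclopropane F4. Hydrogenolysis of the distal cyclopropane bond (H2, PtO2, AcOH) gives the gem-dimethyl compound 12.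

Further compounds
F1 | step 14 | (E)-7-(bromomethylidene) derivative of 22 | CC(C)c1c(C2=CC[C@]3(C(C)C)C[C@@H]32)c2/C(=C\Br)C(=O)[C@@H]4C(C)(C)CCC[C@]4(C)c2c(OC)c1OC
F2 | step 16 | 7,10'-epoxy ketone from 26 (oxygen cis to C5') | CC(C)c1c2c3[C@]7(O[C@H]7[C@]25CC[C@]6(C(C)C)C[C@@H]65)C(=O)[C@@H]4C(C)(C)CCC[C@]4(C)c3c(OC)c1OC
F3 | step 6 | (5R,10S)-11,12-dimethoxy-4-methylidene-18,19-dinorabieta-8,11,13-triene | CC(C)c1cc2CC[C@@H]3C(=C)CCC[C@]3(C)c2c(OC)c1OC
F4 | step 6 | 4-spirocyclopropane from F3 | CC(C)c1cc2CC[C@@H]3C4(CC4)CCC[C@]3(C)c2c(OC)c1OC
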